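The plan rests on cutting C12–C13 and C11–C15, the two σ-bonds flanking the tetrasubstituted C11=C12 alkene that cyclohexene ring A shares with cyclopentenone ring C. This opens ring A and the twelve-membered ring B together. Since C11=C12 sits between two oxygenated carbons (C10, C18), it is traced back to a mirror-symmetric 2-alkenylcyclopent-4-ene-1,3-dione, while C1 with its C13–C14 and C15–C17 arms is (R)-limonene. In the key step an iron hydride converts the isopropenyl group into the C15 radical, which adds to C11, and the C12 enolate so formed closes onto the C13 aldehyde. The precursor is an open-chain keto aldehyde bearing the enedione.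

Key step: step 9

Remark on numbering (verticillane skeleton):
- C1 = ring-A methine; C2–C3 = CH2CH2; C4 (=C20H2); C5 = CH2; C6 = CH(OAc).
- C7=C8 (C19H3 on C8); C9 = CH; C10 = C=O; C11=C12; C13–C14 = CH2CH2.
- C15 carries C16H3 and C17H3; C18 = CH(OAc), bonded to C9 and C12.
- Ring A = C1/C14/C13/C12/C11/C15. Ring B = C1–C11 plus C15. Ring C = C9/C10/C11/C12/C18.

Remark on the chemistry: stereocentres that a later step erases (C9 in 12; the ring centres in 13; C9 and C13 in 16) are expected as mixtures and are left open in the SMILES.

Step 1
Reactants: 1 (R)-(+)-limonene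
Product: 3 keto acetal (5R)-7,7-dimethoxy-5-(prop-1-en-2-yl)heptan-2-one, via keto aldehyde 2 (not isolated)
Conditions: O3 (1 equiv), CH2Cl2–MeOH, −78 °C; Me2S; then p-TsOH (cat.), MeOH, rt
Reagents that add atoms: ozone [O-][O+]=O; methanol CO
Why: Chemoselective ozonolysis takes the electron-richer trisubstituted ring alkene before the isopropenyl group, acid-catalysed acetalisation then takes the aldehyde but not the ketone, and C1 is carried over from limonene unchanged.

Step 2
Reactants: 4 but-2-yn-1-ol
Product: 6 (E)-3-iodobut-2-en-1-ol, via alkenylzirconocene 5 (not isolated)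
Conditions: Cp2Zr(H)Cl (2.2 equiv), THF, rt; then I2, 0 °C
Reagents that add atoms: iodine II
Why: Syn hydrozirconation should place zirconium on the less hindered methyl-bearing alkyne carbon and iodinolysis goes with retention, which fixes the E geometry of the later C7=C8 alkene.

Step 3
Reactants: 6 (E)-3-iodobut-2-en-1-ol
Product: 7 (E)-3-iodobut-2-enal
Conditions: MnO2, CH2Cl2, rt
Reagents that add atoms: none
Why: Allylic oxidation with MnO2 stops at the enal and leaves the vinyl iodide and its geometry untouched.

Step 4
Reactants: 3 keto acetal; 7 (E)-3-iodobut-2-enal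
Product: 9 (2E,4S,9R)-4-hydroxy-2-iodo-11,11-dimethoxy-9-(prop-1-en-2-yl)undec-2-en-6-one, via boron enolate 8 (not isolated)
Conditions: (+)-Ipc2BCl, Et3N, Et2O, 0 °C; then 7, −78 to −20 °C; H2O2, MeOH, pH 7 buffer
Reagents that add atoms: none
Why: In this diisopinocampheylboron-mediated methyl ketone aldol, enolisation occurs on the methyl side and the (+)-Ipc ligands should direct the enolate to the Si face of the enal, which sets C6 as S under reagent control.

Step 5
Reactants: 9 aldol adduct
Product: 10 (2E,4S,9R)-4-(tert-butyldimethylsilyloxy)-2-iodo-11,11-dimethoxy-9-(prop-1-en-2-yl)undec-2-en-6-one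
Conditions: TBSCl, imidazole, DMF, rt
Reagents that add atoms: tert-butyldimethylsilyl chloride CC(C)(C)[Si](C)(C)Cl
Why: Silyl ether formation under mild base masks C6–OH as a poor leaving group, which guards against β-elimination next to the C4 ketone and against vinylogous elimination once C9–H becomes acidic.

Step 6
Reactants: 10 silyl ether; 11 furfural
Product: 12 (2E,4S,9R)-4-(tert-butyldimethylsilyloxy)-1-(furan-2-yl)-1-hydroxy-11,11-dimethoxy-2-methyl-9-(prop-1-en-2-yl)undec-2-en-6-one (both C1 carbinol epimers)
Conditions: CrCl2 (excess), NiCl2 (cat.), DMSO, rt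
Reagents that add atoms: none
Why: The Nozaki–Hiyama–Kishi coupling forms C8–C9 with retention of alkene geometry and adds to the aldehyde only, sparing the C4 ketone and the acetal; the new carbinol centre is uncontrolled and is lost in step 7.

Step 7
Reactants: 12 furyl carbinol
Product: 13 (3R,8S,9E)-8-(tert-butyldimethylsilyloxy)-10-(trans-5-hydroxy-2-oxocyclopent-3-en-1-yl)-6-oxo-3-(prop-1-en-2-yl)undec-9-enal (both trans ring antipodes)
Conditions: Dy(OTf)3 (cat.), t-BuOH–H2O, 80 °C
Reagents that add atoms: water O
Why: In the Piancatelli rearrangement, ionisation of the carbinol, water addition to the furan, ring opening and conrotatory 4π closure give the trans-4-hydroxy-5-alkenylcyclopentenone, the same aqueous Lewis acid hydrolyses the acetal to the C13 aldehyde, and the ring stereocentres are erased in step 8.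

Step 8
Reactants: 13 hydroxy enone aldehyde
Product: 14 (3R,8S,9E)-8-(tert-butyldimethylsilyloxy)-10-(2,5-dioxocyclopent-3-en-1-yl)-6-oxo-3-(prop-1-en-2-yl)undec-9-enal
Conditions: Dess–Martin periodinane, CH2Cl2, 0 °C to rt
Reagents that add atoms: none
Why: Dess–Martin oxidation of the allylic alcohol under non-basic conditions gives the enedione, which stays in the diketo form because its enol would be a cyclopentadienone, and it merges the stereoisomers of 13 into one compound.

Step 9
Reactants: 14 enedione keto aldehyde
Product: 16 tricyclic C13-hydroxy 10,18-dione (rings A to C closed), via macrocyclic iron enolate 15 (not isolated)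
Conditions: Fe(acac)3 (0.3 equiv), PhSiH2(OiPr) (slow addition), i-PrOH, 1,2-dichloroethane, 1 mM, 40 °C
Reagents that add atoms: none
Why: Hydrogen-atom transfer from the iron hydride to the only 1,1-disubstituted alkene gives the tertiary C15 radical, which adds to an enedione carbon (C11–C15), and reduction of the resulting C12 radical by divalent iron gives an iron enolate that attacks the C13 aldehyde (C12–C13), so the step is a Giese addition–aldol radical–polar crossover. The closest known reaction type is the iron-catalysed hydrogen-atom-transfer annulation of γ,δ-unsaturated aldehydes with enones to cyclohexanols. Ring B closes in a 12-exo-trig radical addition under high dilution and ring A in a 6-(enolexo)-exo-trig aldol. C11 and C12 are set cis by the three-atom C15–C1–C14 link and on the face of ring C that carries the C8 chain, the C13 carbinol is uncontrolled, and all three are erased in step 10, whereas C1 and C6 are untouched. The step needs chemoselective hydrogen-atom transfer, secured by keeping C4 as a ketone so that the hindered trisubstituted C7=C8 alkene is the only other isolated alkene, and it needs no regiocontrol because the local mirror plane of the enedione makes attack at either alkene carbon give the same constitution. The polarity match between the nucleophilic tertiary radical and the doubly activated alkene should let ring closure compete with premature reduction of the radical.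

Step 10
Reactants: 16 tricyclic hydroxy dione
Product: 18 tricyclic 11-ene-10,18-dione (C4 ketone; C6 OTBS; 1S,6S,9S), via alkylidene tautomer 17 (not isolated)
Conditions: camphorsulfonic acid (cat.), 4 Å molecular sieves, toluene, 70 °C
Reagents that add atoms: none
Why: Acid-catalysed aldol dehydration gives the C12=C13 alkylidene tautomer, a prototropic shift through the C10 dienol should move the alkene to the ring fusion (as exocyclic itaconic-type systems pass into endocyclic citraconic-type ones), and the acidic C9–H equilibrates so that C8 lies on the same face as C2, the only strain-free way for the seven-atom C2–C8 bridge to span rings A and C (thermodynamic control by C1).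

Step 11
Reactants: 18 tricyclic enedione
Product: 19 (18R)-18-hydroxy-11-en-10-one (C4 ketone; C6 OTBS)
Conditions: NaBH4 (1 equiv), CeCl3·7H2O, MeOH, −78 °C
Reagents that add atoms: none
Why: In the Luche 1,2-reduction the hydride should take the highly electrophilic enedione before the C4 ketone, take C18 rather than C10 (which is shielded by the C15 gem-dimethyl group), and approach from the face opposite the C2–C8 bridge, which sets C18 as R with the hydroxyl cis to C8.

Step 12
Reactants: 19 hydroxy enone ketone
Product: 20 (18R)-18-hydroxy-4(20),11-dien-10-one (C6 OTBS)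
Conditions: Zn, CH2Br2, TiCl4, THF–CH2Cl2, 0 °C to rt
Reagents that add atoms: dibromomethane BrCBr
Why: The non-basic Takai–Lombardo methylenation tolerates the free hydroxyl and the β-silyloxy ketone without elimination or epimerisation and should take the open C4 ketone rather than the C10 enone carbonyl wedged between C9 and the C15 quaternary carbon.

Step 13
Reactants: 20 silyl ether
Product: 21 (6S,18R)-6,18-diol
Conditions: HF·pyridine, THF, 0 °C to rt
Reagents that add atoms: none
Why: Fluoride-mediated desilylation under mildly acidic conditions frees C6–OH without the base that could epimerise C9 or eliminate at C18.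

Step 14
Reactants: 21 diol
Product: 22 target diacetate CNP0121312.1
Conditions: Ac2O, pyridine, DMAP (cat.), CH2Cl2, 0 °C to rt
Reagents that add atoms: acetic anhydride CC(=O)OC(C)=O
Why: DMAP-catalysed acylation esterifies both secondary alcohols with retention at C6 and C18.

Compound list
1 | (R)-(+)-limonene | CC1=CC[C@@H](CC1)C(C)=C | starting material
2 | (3R)-6-oxo-3-(prop-1-en-2-yl)heptanal | CC(=O)CC[C@H](CC=O)C(C)=C | intermediate
3 | (5R)-7,7-dimethoxy-5-(prop-1-en-2-yl)heptan-2-one | CC(=O)CC[C@H](CC(OC)OC)C(C)=C | intermediate
4 | but-2-yn-1-ol | CC#CCO | starting material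
5 | (E)-alkenylzirconocene chloride, zirconium on the methyl-bearing carbon, oxygen bound as zirconocene alkoxide | C/C(=C\CO[Zr](Cl)(C1C=CC=C1)C1C=CC=C1)[Zr](Cl)(C1C=CC=C1)C1C=CC=C1 | intermediate
6 | (E)-3-iodobut-2-en-1-ol | C/C(I)=C\CO | intermediate
7 | (E)-3-iodobut-2-enal | C/C(I)=C\C=O | intermediate
8 | terminal diisopinocampheylboron enolate of 3 | C=C(CC[C@H](CC(OC)OC)C(C)=C)OB([C@H]1C[C@H]2C[C@@H]([C@@H]1C)C2(C)C)[C@H]1C[C@H]2C[C@@H]([C@@H]1C)C2(C)C | intermediate
9 | (2E,4S,9R)-4-hydroxy-2-iodo-11,11-dimethoxy-9-(prop-1-en-2-yl)undec-2-en-6-one | I/C(C)=C/[C@@H](O)CC(=O)CC[C@H](CC(OC)OC)C(C)=C | intermediate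
10 | 4-O-TBS ether of 9 | I/C(C)=C/[C@@H](O[Si](C)(C)C(C)(C)C)CC(=O)CC[C@H](CC(OC)OC)C(C)=C | intermediate
11 | furfural | O=Cc1ccco1 | starting material
12 | furyl carbinol (carbinol centre open) | OC(c1ccco1)/C(C)=C/[C@@H](O[Si](C)(C)C(C)(C)C)CC(=O)CC[C@H](CC(OC)OC)C(C)=C | intermediate
13 | trans-4-hydroxy-5-alkenylcyclopent-2-enone keto aldehyde (ring centres open) | O=C1C=CC(O)C1/C(C)=C/[C@@H](O[Si](C)(C)C(C)(C)C)CC(=O)CC[C@H](CC=O)C(C)=C | intermediate
14 | 2-alkenylcyclopent-4-ene-1,3-dione keto aldehyde | O=C1C=CC(=O)C1/C(C)=C/[C@@H](O[Si](C)(C)C(C)(C)C)CC(=O)CC[C@H](CC=O)C(C)=C | intermediate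
15 | twelve-membered Giese adduct, iron C12 enolate (drawn as the enol) | O=C1CC[C@H](CC=O)C(C)(C)[C@@H]2C=C(O)[C@@H](C2=O)/C(C)=C/[C@@H](O[Si](C)(C)C(C)(C)C)C1 | intermediate
16 | tricyclic C13-hydroxy 10,18-dione, cis C11/C12 fusion (drawn as the diketone; C9 and C13 open) | O=C1CC[C@@H]2CC(O)[C@H]3[C@H](C(=O)C(/C(C)=C/[C@@H](O[Si](C)(C)C(C)(C)C)C1)C3=O)C2(C)C | intermediate
17 | C12=C13 alkylidene tautomer (drawn as the C18 enol) | O=C1CC[C@@H]2CC=C3C(O)=C(C(=O)[C@@H]3C2(C)C)/C(C)=C/[C@@H](O[Si](C)(C)C(C)(C)C)C1 | intermediate
18 | tricyclic 11-ene-10,18-dione, C4 ketone, C6 OTBS | O=C1CC[C@@H]2CCC3=C(C(=O)[C@@H](/C(C)=C/[C@@H](O[Si](C)(C)C(C)(C)C)C1)C3=O)C2(C)C | intermediate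
19 | (18R)-18-hydroxy-11-en-10-one, C4 ketone, C6 OTBS | O=C1CC[C@@H]2CCC3=C(C(=O)[C@@H](/C(C)=C/[C@@H](O[Si](C)(C)C(C)(C)C)C1)[C@H]3O)C2(C)C | intermediate
20 | (18R)-18-hydroxy-4(20),11-dien-10-one, C6 OTBS | C=C1CC[C@@H]2CCC3=C(C(=O)[C@@H](/C(C)=C/[C@@H](O[Si](C)(C)C(C)(C)C)C1)[C@H]3O)C2(C)C | intermediate
21 | (6S,18R)-6,18-diol | C=C1CC[C@@H]2CCC3=C(C(=O)[C@@H](/C(C)=C/[C@@H](O)C1)[C@H]3O)C2(C)C | intermediate
22 | CNP0121312.1, (1R,6S,9S,18R)-6,18-diacetate | C=C1CC[C@@H]2CCC3=C(C(=O)[C@@H](/C(C)=C/[C@@H](OC(C)=O)C1)[C@H]3OC(C)=O)C2(C)C | target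

Total steps: 14. Longest linear sequence: 13 steps (4 to 22, steps 2–14).

Steps most likely to fail

Step 9.
- What may go wrong: the C15 radical may be quenched by a second hydrogen-atom transfer (net hydrogenation of the isopropenyl group). The enedione may also be reduced by the hydride source before the slow twelve-membered ring closure occurs, and oligomerisation is a further drain.
- Fallback, from 10 back to 18: the order of ring closures is inverted, so the radical step becomes bimolecular and the macrocycle is closed by a cross-coupling. The acetal of 10 is hydrolysed (PPTS, wet acetone) to the iodo keto aldehyde F1. The same iron-hydride annulation is then run with an excess of commercial cyclopent-4-ene-1,3-dione to give the bicyclic hydroxy dione F2. This is dehydrated as in step 10 to the C9-unsubstituted enedione F3. Ring B is closed at C8–C9 by intramolecular alkenylation of the soft C9 enolate with the vinyl iodide (Pd2(dba)3, P(t-Bu)3, Cs2CO3, toluene, high dilution). That coupling proceeds with retention of alkene geometry and cannot be diverted into a Heck reaction, because C11=C12 is by then tetrasubstituted.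

Step 10.
- What may go wrong: the prototropic shift may stall because enolisation of the 1,3-dione at C9 parks the material as the extended enol of the alkylidene tautomer. Forcing the acid invites loss of the silyl ether.
- Fallback, from 16 (through 17) back to 18: C9 is blocked so that the 1,3-dione cannot enolise. The dehydrated material is sulfenylated at C9 (N-(phenylthio)succinimide, Et3N) to the 9-phenylthio alkylidene dione F4. In F4 the only acidic position left is H11, so catalytic DBU should carry the alkene into the ring fusion to give the 9-phenylthio enedione F5. Thiophilic desulfenylation (PhSH, Et3N) followed by protonation of the C9 enolate then delivers 18.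

Step 11.
- What may go wrong: hydride may be consumed in deprotonating the acidic C9–H, leaving an unreactive enolate. Site selectivity may also be poor, with attack at C10 or at the C4 ketone.
- Fallback, from 16 back to 20: the competing ketone is removed first, and substrate control is replaced by catalyst control with a neutral borane. Takai–Lombardo methylenation is run on 16, whose enolised 1,3-dione is masked as its metal enolate, to give the 4(20)-methylene hydroxy dione F6. Dehydration as in step 10 gives the 4(20)-methylene enedione F7. Reduction with (S)-Me-CBS oxazaborolidine and catecholborane (toluene, −78 °C) should then select between the two pseudo-enantiotopic ring carbonyls. Attack at C18 from the open face is the matched case, whereas attack at C10 would have to come from the bridged face.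

Further compounds
F1 | step 9 | (3R,8S,9E)-8-(tert-butyldimethylsilyloxy)-10-iodo-6-oxo-3-(prop-1-en-2-yl)undec-9-enal | I/C(C)=C/[C@@H](O[Si](C)(C)C(C)(C)C)CC(=O)CC[C@H](CC=O)C(C)=C
F2 | step 9 | bicyclic C13-hydroxy 10,18-dione with open C2–C8 chain ending in the vinyl iodide | I/C(C)=C/[C@@H](O[Si](C)(C)C(C)(C)C)CC(=O)CC[C@@H]1CC(O)C2C(C(=O)CC2=O)C1(C)C
F3 | step 9 | bicyclic C9-unsubstituted 11-ene-10,18-dione with open C2–C8 chain ending in the vinyl iodide | I/C(C)=C/[C@@H](O[Si](C)(C)C(C)(C)C)CC(=O)CC[C@@H]1CCC2=C(C(=O)CC2=O)C1(C)C
F4 | step 10 | 9-phenylthio C12=C13 alkylidene 10,18-dione | O=C1CC[C@@H]2CC=C3C(=O)C(Sc4ccccc4)(C(=O)[C@@H]3C2(C)C)/C(C)=C/[C@@H](O[Si](C)(C)C(C)(C)C)C1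
F5 | step 10 | 9-phenylthio 11-ene-10,18-dione | O=C1CC[C@@H]2CCC3=C(C(=O)C(Sc4ccccc4)(/C(C)=C/[C@@H](O[Si](C)(C)C(C)(C)C)C1)C3=O)C2(C)C
F6 | step 11 | 4(20)-methylene analogue of 16 | C=C1CC[C@@H]2CC(O)[C@H]3[C@H](C(=O)C(/C(C)=C/[C@@H](O[Si](C)(C)C(C)(C)C)C1)C3=O)C2(C)C
F7 | step 11 | 4(20)-methylene analogue of 18 | C=C1CC[C@@H]2CCC3=C(C(=O)[C@@H](/C(C)=C/[C@@H](O[Si](C)(C)C(C)(C)C)C1)C3=O)C2(C)C
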